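## Retrosynthetic overview

1. The target is opened last: saponification of a bridging cyclic enol ether and gem-diprenylation at C3 of a C5-acylated, ether-bridged spiro trione; the acyl group goes on the only free β-diketone carbon of that bridged compound.
2. Key disconnection is the C7'–O bond: a trione enol oxygen adds across the 7'-methylidene of a spiro trione whose spiro carbon still has two identical carbonyl neighbours. Only the carbonyl oxygen 1,3-diaxial to C7' can reach, so this one C–O bond sets C7' and makes the two spiro carbonyls different.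
3. The spiro trione comes from a 2-alkylphloroglucinol by oxidative 6-endo radical spirocyclisation onto an isopropenyl group.
4. The 2-alkylphloroglucinol comes from phloroglucinol and a cyclopentane β-hydroxy aldehyde (reductive alkylation); the aldehyde comes from (S)-limonene by ozonolysis/aldol condensation, epoxidation and reductive epoxide opening.
5. Ring order: cyclopentane (ring contraction of limonene), then spiro cyclohexane plus bridging oxolane in one pot; the trione ring is the phloroglucinol ring, dressed last with acyl and prenyl groups.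

Assumption: the target is treated as the keto–enol tautomer of the given SMILES and commercial (S)-(−)-limonene of high ee is the chiral source. Locants follow spiro[cyclohexane-1,5'-indene] numbering: C1 spiro, C2 the flanking carbonyl next to the diprenyl carbon C3, C5 the acyl-bearing carbon, C6 the other flanking carbonyl, C3' and C7' the carbinol carbons, C3a' and C7a' the ring-fusion carbons.

## Route

Step 1
Reactants: 1 (S)-(−)-limonene
Product: 3 (5R)-2-methyl-5-(prop-1-en-2-yl)cyclopent-1-ene-1-carbaldehyde, via keto aldehyde 2 (not isolated)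
Conditions: O3 (1.0 equiv, metered), CH2Cl2, −78 °C; Me2S, −78 to 20 °C; then piperidine (0.3 equiv), AcOH (0.3 equiv), 40 °C, same flask
Reagents that add atoms: ozone, [O-][O+]=O
Why: Ozone cleaves the electron-rich trisubstituted ring alkene in preference to the 1,1-disubstituted isopropenyl group (chemoselective ozonolysis, reductive work-up), and piperidinium acetate drives the intramolecular enamine aldol condensation of 2 to the cyclopentene carbaldehyde; the limonene stereocentre is not enolisable and becomes C7a'.

Step 2
Reactants: 3 (5R)-2-methyl-5-(prop-1-en-2-yl)cyclopent-1-ene-1-carbaldehyde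
Product: 4 (1R,2R,5S)-5-methyl-2-(prop-1-en-2-yl)-6-oxabicyclo[3.1.0]hexane-1-carbaldehyde
Conditions: H2O2 (30% aq., 1.5 equiv), NaOH (0.2 equiv), MeOH, 0 °C
Reagents that add atoms: hydrogen peroxide, OO
Why: Weitz–Scheffer nucleophilic epoxidation touches only the enal double bond, and the oxirane closes on the face opposite the neighbouring isopropenyl group, which fixes the future C3'–O bond trans to that group.

Step 3
Reactants: 4 (1R,2R,5S)-5-methyl-2-(prop-1-en-2-yl)-6-oxabicyclo[3.1.0]hexane-1-carbaldehyde
Product: 6 (1R,2S,5S)-2-hydroxy-2-methyl-5-(prop-1-en-2-yl)cyclopentane-1-carbaldehyde, via formyl epimer 5 (not isolated)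
Conditions: SmI2 (2.05 equiv), THF–MeOH, −90 °C; pH 7 buffer; then DBU (0.05 equiv), CH2Cl2, −20 °C
Reagents that add atoms: none
Why: Reductive cleavage of an α,β-epoxy carbonyl compound by SmI2 (divalent samarium: ketyl, rupture of the α C–O bond, second electron transfer, protonation) leaves the β C–O bond and its configuration untouched, and base epimerisation of the formyl-bearing carbon gives the thermodynamic isomer with CHO trans to both flanking carbon substituents and cis to OH, which sets C3a'.

Step 4
Reactants: 6 (1R,2S,5S)-2-hydroxy-2-methyl-5-(prop-1-en-2-yl)cyclopentane-1-carbaldehyde; 7 phloroglucinol (benzene-1,3,5-triol)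
Product: 9 2-{[(1R,2S,5S)-2-hydroxy-2-methyl-5-(prop-1-en-2-yl)cyclopentyl]methyl}benzene-1,3,5-triol, via quinone methide 8 (not isolated)
Conditions: 7 (3 equiv), Hantzsch ester (diethyl 2,6-dimethyl-1,4-dihydropyridine-3,5-dicarboxylate, 1.3 equiv), AcOH (0.2 equiv), THF, 30 °C
Reagents that add atoms: none
Why: Three-component reductive alkylation: acid-catalysed, reversible Friedel–Crafts hydroxyalkylation of the very electron-rich arene gives quinone methide 8, which is reduced irreversibly by hydride transfer from the Hantzsch ester while diarylmethane adducts revert; no stereocentre is formed and amine-free conditions avoid dehydration of the β-hydroxy aldehyde.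

Step 5
Reactants: 9 2-{[(1R,2S,5S)-2-hydroxy-2-methyl-5-(prop-1-en-2-yl)cyclopentyl]methyl}benzene-1,3,5-triol
Product: 11 bridged enol ether (O-7' bonded to C2; C2=C3 enol ether; C4 and C6 carbonyls; 3'S,3a'R,7'R,7a'S), via spiro trione 10 (not isolated)
Conditions: Mn(OAc)3·2H2O (2.2 equiv), Cu(OAc)2·H2O (0.2 equiv), AcOH, N2, 25 °C; then TsOH·H2O (0.05 equiv), 25 °C
Reagents that add atoms: none
Why: Proposed new method: dearomatising oxidative 6-endo spirocyclisation of a free 2-alkylphloroglucinol joined in one pot to a desymmetrising transannular hydroalkoxylation — Mn(OAc)3 (trivalent manganese) oxidises the trione-type enol of 9 to the tertiary radical at the alkylated ring carbon, which adds to the CH2 terminus of the isopropenyl group through a chair fused trans to the cyclopentane (6-endo is the normal mode for 1,3-dicarbonyl radicals with 1,1-disubstituted alkenes); Cu(OAc)2 (divalent copper) converts the tertiary radical into alkene 10, whose spiro carbon still has two identical carbonyl neighbours; TsOH then gives the C7' cation, which is captured only by the oxygen of the carbonyl 1,3-diaxial to it (five-membered ring), so the new C7'–O bond is axial (anti to H-7a'), the methyl equatorial, and the two spiro carbonyls become different; closest known reaction types: Mn(OAc)3/Cu(OAc)2 oxidative free-radical cyclisation of 2-alkyl-1,3-dicarbonyl compounds and of dearomatised acylphloroglucinols, and acid-catalysed cyclisation of 2-(2-methylallyl)-1,3-diones to dihydrofurans.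

Step 6
Reactants: 11 bridged enol ether; 12 3-methylbutanoic acid
Product: 14 5-(3-methylbutanoyl) bridged enol ether, via enol ester 13 (not isolated)
Conditions: 12 (1.1 equiv), DCC (1.1 equiv), DMAP (0.3 equiv), CH2Cl2, 0 to 25 °C
Reagents that add atoms: none
Why: Steglich-type O-acylation followed by DMAP-mediated O-to-C acyl migration (the one-pot C-acylation of cyclic 1,3-diones) puts the acyl group on C5, the only carbon between two free carbonyls (C3 is the non-nucleophilic α-carbon of the bridging vinylogous ester), so the acyl group ends next to the carbonyl anti to the ether bridge, which turns the desymmetrisation of step 5 into the correct spiro configuration.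

Step 7
Reactants: 14 5-(3-methylbutanoyl) bridged enol ether; 15 1-bromo-3-methylbut-2-ene (prenyl bromide)
Product: 18 target CNP0198642.4, via hydroxy trione 16 (not isolated), via monoprenyl trione 17 (not isolated)
Conditions: KOH (5 equiv), H2O–1,4-dioxane, 75 °C; then 0 °C, 15 (2.5 equiv); HCl (aq.) to pH 3
Reagents that add atoms: water, O
Why: Saponification of the vinylogous ester (addition–elimination at the sp2 carbon C2, so the C7'–O bond and its configuration are kept) gives the dianion of 16, whose only nucleophilic ring carbon C3 is C-alkylated twice (dearomatising gem-dialkylation as in lupulone-type syntheses); once C3 is quaternary the ether cannot re-form.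

## Compound list

1 | (S)-(−)-limonene, (4S)-1-methyl-4-(prop-1-en-2-yl)cyclohex-1-ene | CC1=CC[C@H](CC1)C(C)=C | starting material
2 | (3S)-6-oxo-3-(prop-1-en-2-yl)heptanal | O=CC[C@H](CCC(C)=O)C(C)=C | intermediate
3 | (5R)-2-methyl-5-(prop-1-en-2-yl)cyclopent-1-ene-1-carbaldehyde | O=CC1=C(C)CC[C@@H]1C(C)=C | intermediate
4 | (1R,2R,5S)-5-methyl-2-(prop-1-en-2-yl)-6-oxabicyclo[3.1.0]hexane-1-carbaldehyde (oxirane trans to isopropenyl) | O=C[C@@]12[C@H](CC[C@]1(C)O2)C(C)=C | intermediate
5 | (1S,2S,5S)-2-hydroxy-2-methyl-5-(prop-1-en-2-yl)cyclopentane-1-carbaldehyde (formyl cis to isopropenyl) | O=C[C@H]1[C@H](CC[C@]1(C)O)C(C)=C | intermediate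
6 | (1R,2S,5S)-2-hydroxy-2-methyl-5-(prop-1-en-2-yl)cyclopentane-1-carbaldehyde (formyl trans to isopropenyl, cis to OH) | O=C[C@@H]1[C@H](CC[C@]1(C)O)C(C)=C | intermediate
7 | phloroglucinol, benzene-1,3,5-triol | Oc1cc(O)cc(O)c1 | starting material
8 | (6Z)-6-{[(1R,2S,5S)-2-hydroxy-2-methyl-5-(prop-1-en-2-yl)cyclopentyl]methylidene}-3,5-dihydroxycyclohexa-2,4-dien-1-one (one tautomer and geometry drawn) | O=C1C=C(O)C=C(O)/C1=C/[C@@H]1[C@H](CC[C@]1(C)O)C(C)=C | intermediate
9 | 2-{[(1R,2S,5S)-2-hydroxy-2-methyl-5-(prop-1-en-2-yl)cyclopentyl]methyl}benzene-1,3,5-triol | Oc1cc(O)c(C[C@@H]2[C@H](CC[C@]2(C)O)C(C)=C)c(O)c1 | intermediate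
10 | (3'S,3a'R,7a'S)-3'-hydroxy-3'-methyl-7'-methylideneoctahydrospiro[cyclohexane-1,5'-indene]-2,4,6-trione (trans ring fusion; spiro carbon not a stereocentre) | C=C1CC2(C[C@@H]3[C@@H]1CC[C@]3(C)O)C(=O)CC(=O)CC2=O | intermediate
11 | bridged enol ether: O-7' of the (3'S,3a'R,7'R,7a'S)-3',7'-dihydroxy-3',7'-dimethyl spiro trione bonded to C2 (C2=C3 enol ether, C4 and C6 carbonyls, 3'-OH free) | O=C1CC(=O)C=C2O[C@]3(C)C[C@]12C[C@@H]1[C@@H]3CC[C@]1(C)O | intermediate
12 | 3-methylbutanoic acid (isovaleric acid) | CC(C)CC(=O)O | starting material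
13 | enol 3-methylbutanoate of 11 (acyl on the oxygen at C4) | CC(C)CC(=O)OC1=CC(=O)[C@@]23C[C@@H]4[C@H](CC[C@]4(C)O)[C@@](C)(C2)OC3=C1 | intermediate
14 | 5-(3-methylbutanoyl) derivative of 11 (acyl on the carbon between C4 and C6, enol form) | CC(C)CC(=O)C1=C(O)C=C2O[C@]3(C)C[C@]2(C[C@@H]4[C@@H]3CC[C@]4(C)O)C1=O | intermediate
15 | 1-bromo-3-methylbut-2-ene (prenyl bromide) | CC(C)=CCBr | starting material
16 | (3'S,3a'R,7'R,7a'S)-3',7'-dihydroxy-3',7'-dimethyl-5-(3-methylbutanoyl)octahydrospiro[cyclohexane-1,5'-indene]-2,4,6-trione (C2 carbonyl syn to 7'-OH, C3 unsubstituted) | CC(C)CC(=O)C1=C(O)CC(=O)[C@@]2(C[C@@H]3[C@H](CC[C@]3(C)O)[C@](C)(O)C2)C1=O | intermediate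
17 | 3-(3-methylbut-2-enyl) derivative of 16 (enol form) | CC(C)=CCC1=C(O)[C@@]2(C[C@@H]3[C@H](CC[C@]3(C)O)[C@](C)(O)C2)C(=O)C(C(=O)CC(C)C)=C1O | intermediate
18 | CNP0198642.4, the 3,3-bis(3-methylbut-2-enyl) derivative of 16 | CC(C)=CCC1(CC=C(C)C)C(=O)[C@@]2(C[C@@H]3[C@H](CC[C@]3(C)O)[C@](C)(O)C2)C(=O)C(C(=O)CC(C)C)=C1O | target

## Step count and risk

Total step count: 7. Longest linear sequence: 7 steps (1 to 18); 7, 12 and 15 are bought.

The three steps most likely to fail:

Step 5 (the proposed new step). The electron-rich phenol may couple intermolecularly or over-oxidise, and part of the radical may close 5-exo. Fallback with known chemistry: set out from 6 and chlorinate the isopropenyl group in the ene sense (NCS, PhSeCl cat., CH2Cl2) to give (1R,2S,5S)-5-(3-chloroprop-1-en-2-yl)-2-hydroxy-2-methylcyclopentane-1-carbaldehyde F2. Reductive alkylation of 7 under the conditions of step 4 gives 2-{[(1R,2S,5S)-5-(3-chloroprop-1-en-2-yl)-2-hydroxy-2-methylcyclopentyl]methyl}benzene-1,3,5-triol F3. Intramolecular dearomatising C-allylation (Pd(PPh3)4, zerovalent palladium, K2CO3, MeCN; both termini of the 2-substituted allyl unit are equivalent) closes the spiro ring without any oxidant and comes back at 10, which TsOH converts to 11 as in the second stage of step 5.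

Step 4. Diarylmethane formation or loss of water from 6 (back to 3, then chromene formation) can spoil the mono-alkylation. Fallback: set out from 6 and 7, add thiophenol (AcOH cat., CH2Cl2) so that the quinone methide is captured as the stable benzylic sulfide 2-{[(1R,2S,5S)-2-hydroxy-2-methyl-5-(prop-1-en-2-yl)cyclopentyl](phenylsulfanyl)methyl}benzene-1,3,5-triol F1 (both epimers at the sulfur-bearing carbon), isolate it, and cleave the C–S bond by radical reduction (Bu3SnH, AIBN, toluene, 80 °C) to come back at 9.

Step 7. Hydroxide attack on the vinylogous ester of an already anionic triketone may be slow, and O-prenylation can compete with the second C-alkylation. Fallback: set out from 14 and replace hydroxide opening and SN2 alkylation by an acid-assisted Tsuji–Trost sequence (Pd(PPh3)4, 2-methylbut-3-en-2-ol, AcOH cat., wet THF, 50 °C). Reversible acid-catalysed hydration of the enol ether supplies 16, whose neutral enol is C-prenylated twice (through 17) at the less hindered terminus of the prenyl palladium complex; the second prenylation makes re-closure impossible, and the sequence comes back at 18 without any new isolated compound.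

## Further compounds

F1 | step 4 | 2-{[(1R,2S,5S)-2-hydroxy-2-methyl-5-(prop-1-en-2-yl)cyclopentyl](phenylsulfanyl)methyl}benzene-1,3,5-triol (both epimers at the sulfur-bearing carbon) | Oc1cc(O)c(C(Sc2ccccc2)[C@@H]2[C@H](CC[C@]2(C)O)C(C)=C)c(O)c1
F2 | step 5 | (1R,2S,5S)-5-(3-chloroprop-1-en-2-yl)-2-hydroxy-2-methylcyclopentane-1-carbaldehyde | O=C[C@@H]1[C@H](CC[C@]1(C)O)C(=C)CCl
F3 | step 5 | 2-{[(1R,2S,5S)-5-(3-chloroprop-1-en-2-yl)-2-hydroxy-2-methylcyclopentyl]methyl}benzene-1,3,5-triol | Oc1cc(O)c(C[C@@H]2[C@H](CC[C@]2(C)O)C(=C)CCl)c(O)c1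
F0 | step 7 | none | none
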